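## The problem

Compound 16 is quercetin carrying hydrogen sulfate esters on both oxygens of the ring B catechol, with the 3-, 5- and 7-hydroxyls free. The skeleton is a planar 2-aryl-3-hydroxychromen-4-one: ring A (C4a, C5, C6, C7, C8, C8a) is fused to the pyranone ring C (O1, C2, C3, C4, C4a, C8a), and ring B sits on C2. There is no stereocentre, so the task is one of regiochemistry and of telling five hydroxyls apart. Only O3' and O4' may be sulfated, so ring B has to be unmasked alone while O3, O5 and O7 stay covered. Aryl sulfate half-esters do not survive acid, Lewis acids, heat or carbanion chemistry; they must be made last but one, and the final deprotection must be neutral, which points to hydrogenolysis of benzyl ethers. The C3 oxygen should be in place from the start, so that no late oxidation of an electron-rich flavone is needed. The enabling feature is ring A: C5, C7 and C8a carry oxygen on alternate carbons and C4a carries the C4 acyl group, so ring A is an acylphloroglucinol, the aromatised fold of a poly-β-carbonyl chain that continues through C4, C3 and C2. Because the two hydroxyls flanking C4a are equivalent, ring C can close from either one to the same chromenone.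

## Retrosynthesis

Chain numbering of the open precursor maps onto the flavone as C1→C5, C2→C6, C3→C7, C4→C8, C5→C8a, C6→C4a, C7→C4, C8→C3, C9→C2.

**End game (16 back to 12).** The three O–benzyl bonds of 15 are cut last in the forward sense, because hydrogenolysis is the one global deprotection that leaves aryl sulfates intact. Cutting the two S–O bonds of 15 leads to catechol 14. The catechol of 14 is traced back to the bis(allyl ether) 13, and the benzyl ethers at O5 and O7 of 13 are traced back to the diol 12. The order is forced: sulfation needs ring B free and ring A covered, so 12, which leaves the ring-forming step with O5 and O7 free, must be benzylated before ring B is opened. The forward reactions asked for are routine: etherification, deallylation under zerovalent-palladium catalysis, O-sulfation and hydrogenolysis.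

**Key disconnection (12 back to 10).** Two bonds are cut together, C4a–C5 and O1–C2, which opens both rings and leads to the acyclic tetraoxo ester 10. Cutting O1–C2 alone would leave a preformed phloroglucinol ring whose hydroxyls must be differentiated before acylation. Cutting C4–C4a alone would demand a stereodefined, fully substituted enol ether acid. The double cut gives a precursor with no ring other than ring B and one enolisable racemic centre, and it places the C3 oxygen (as a benzyl ether on C8) and ring B in the chain from the outset. The forward reaction must fold the chain in the Claisen sense (C6 onto C1) and not in the aldol sense (C2 onto C7), then close O1–C2 by cyclodehydration.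

**Unmasking the ester terminus (10 back to 8).** The C1–OMe bond is cut and C1–C3 are stored as the dioxinone of 8. A free β-keto ester terminus would not survive the strong bases that build the chain, and an open pentacarbonyl chain would fold too early. The dioxinone has no electrophilic ketone and is opened under neutral thermal conditions at the very end. The forward step must release the ester without base or acid.

**Ring B aroyl group (8 back to 7 and 2).** The C8–C9 bond is cut. The neighbouring cut at C6–C7 would need an acyl donor in which C8 already lies between two carbonyl groups, and such a donor would be deprotonated, not attacked, by any carbanion. The cut at C8–C9 puts all the acidity into the nucleophile and leaves as electrophile the benzoate 2, which has no α-hydrogen. The precursor 7 loses the whole of ring B. The forward reaction asks for the trianion of 7 to react at its last-formed, terminal carbanion.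

**Chain assembly (7 back to 5 and 6, 5 back to 3 and 4).** Cutting C6–C7 gives the keto-dioxinone 5 and the acid chloride 6, which supplies C7, C8 and the benzylated C3 oxygen. Cutting C4–C5 gives dioxinone 3 (C1–C4) and acetyl chloride 4 (C5, C6). Both forward steps are terminal C-acylations of dioxinone enolates, and every acylating agent used is either non-enolisable or cheap enough to use with excess nucleophile.

**Ring B ester (2 back to 1).** The two O–allyl bonds are cut to reach commercial 1. Allyl ethers are preferred to acetal protection because the acid needed to dehydrate in the ring-forming step would endanger acetals, and loss of ring B protection at that point would destroy the differentiation of the hydroxyls.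

## Roads not taken

**Alternative 1:** Ring C is cut at C4a–C4, C4–C3 and O1–C2. In the forward sense 3,5-bis(benzyloxy)-2-iodophenol A1, 4-ethynyl-1,2-bis(methoxymethoxy)benzene A2 and carbon monoxide A3 combine under PdCl2(PPh3)2 in a secondary amine by carbonylative Sonogashira coupling and 6-endo oxa-Michael closure to flavone A4.
- Merits: it is highly convergent. Iodophenol A1 brings ring A with O5 and O7 already benzylated, alkyne A2 brings ring B with C2 and C3, and the gas A3 supplies C4. The reaction type is established.
- Weak points for this target: A4 has no oxygen at C3, so a C3 hydroxylation and a benzylation must follow on an electron-rich flavone. Five-membered (aurone-type) closure competes. Iodination to A1 must go ortho to the hydroxyl and not between the two ethers. Alkyne A2 needs its own short synthesis, and A3 is a toxic gas that is normally used under pressure.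
- Comparison: in reliability and convergence this road is the stronger one, and its length is similar. The chosen plan sets against it that the C3 oxygen is built in from 6 at the right oxidation level, that no pressurised toxic gas is needed, and that both rings form in one operation.

**Alternative 2:** Ring A is cut at C5–C6, C7–C8 and C4a–C5. In the forward sense the pyranonyl diazomethyl ketone A5 is irradiated and then heated with (triisopropylsilyloxy)acetylene A6. Wolff rearrangement, [2+2] addition of the ynol ether, four-electron ring opening, six-electron ring closure and tautomerisation give the chromenone A7, with the C5 phenol free and O7 silylated.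
- Merits: ring A regiochemistry follows from the polarity of the ynol ether, O7 arrives protected and distinct from the chelated 5-hydroxyl, and the C3 oxygen is present. The end game would be one step shorter than the chosen one, and in that respect this road is better.
- Weak points: A5 needs a fully substituted 4-pyranone made in many steps and a diazo homologation. The pyranone chromophore competes for light, and A6 is sensitive.
- Comparison: the chosen plan offers a five-step access to its cyclisation precursor from bulk chemicals and no photochemistry or diazo handling, at the cost of one extra protection step after the ring closure.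

**Alternative 3:** Ring C is cut at C4–C4a. In the forward sense the acrylic acid A8, activated as a mixed anhydride, acylates the ortho carbon of its 3,5-bis(benzyloxy)phenoxy ring (Friedel–Crafts) to give the chromenone A9.
- Merits: the acylation of a phloroglucinol diether is favourable and has no regiochemical issue. A9 has exactly the protecting pattern the end game wants, three benzyl ethers and base-labile pivalates on ring B, so depivaloylation, sulfation and hydrogenolysis finish in three steps. That is one fewer than the chosen plan, and the key step is of a known type; on both counts this road is better.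
- Weak points: A8 is a tetrasubstituted enol ether with three different oxygen substituents and a defined geometry (acid cis to aryloxy), and no short, reliable synthesis of it is evident. The acidic activator may cleave the benzyl ether that becomes O5 or the pivalates.
- Comparison: the chosen plan sets against it a geometry-free acyclic precursor from four commercial pieces and two rings closed in the key step, at the price of an unprecedented fold.

Key step: step 6

Assumption: the sulfate half-esters of 15 and 16 are written in the neutral hydrogen sulfate form of the target; in the flask they would be carried as sodium salts, and the acid form is released only at the end.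

## Route

Step 1
Reactants: 1 methyl 3,4-dihydroxybenzoate
Product: 2 methyl 3,4-bis(allyloxy)benzoate
Conditions: allyl bromide (2.5 equiv), K2CO3, DMF, 60 °C
Reagents that add atoms: allyl bromide, C=CCBr
Why: Twofold Williamson etherification of the catechol; the methyl ester is untouched, and allyl ethers tolerate lithium amides, Mg(OMe)2 and aqueous acid yet leave later under zerovalent-palladium catalysis without disturbing benzyl ethers.

Step 2
Reactants: 3 2,2,6-trimethyl-4H-1,3-dioxin-4-one; 4 acetyl chloride
Product: 5 2,2-dimethyl-6-(2-oxopropyl)-4H-1,3-dioxin-4-one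
Conditions: 3 (2 equiv), LiN(SiMe3)2 (2 equiv), THF, −78 °C; then 4 (1 equiv), −78 °C; aq. NH4Cl
Reagents that add atoms: none
Why: γ-Deprotonation gives the lithium dienolate of the dioxinone, which is C-acylated at the exocyclic carbon (vinylogous Claisen-type acylation); the second equivalent of dienolate takes up the acidic proton of 5.

Step 3
Reactants: 5 2,2-dimethyl-6-(2-oxopropyl)-4H-1,3-dioxin-4-one; 6 benzyloxyacetyl chloride
Product: 7 6-[5-(benzyloxy)-2,4-dioxopentyl]-2,2-dimethyl-4H-1,3-dioxin-4-one
Conditions: 5 (2 equiv), LiN(iPr)2 (4.1 equiv), THF, −78 °C; then 6 (1 equiv), −78 to −40 °C; aq. NH4Cl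
Reagents that add atoms: none
Why: The dianion of the keto-dioxinone reacts at its last-formed terminal carbanion with the acid chloride (dianion C-acylation, the standard entry to diketo-dioxinones); excess dianion absorbs the acidic proton of the new diketone.

Step 4
Reactants: 7 6-[5-(benzyloxy)-2,4-dioxopentyl]-2,2-dimethyl-4H-1,3-dioxin-4-one; 2 methyl 3,4-bis(allyloxy)benzoate
Product: 8 6-{6-[3,4-bis(allyloxy)phenyl]-5-(benzyloxy)-2,4,6-trioxohexyl}-2,2-dimethyl-4H-1,3-dioxin-4-one
Conditions: LiN(iPr)2 (4.2 equiv), THF, −78 to 0 °C; then 2 (1.1 equiv), 0 °C to rt; AcOH quench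
Reagents that add atoms: none
Why: Terminal Claisen acylation of a 1,3,5-tricarbonyl trianion by an aromatic ester: the benzyloxy-bearing carbon is the only enolisable site left after two deprotonations and its carbanion is the most nucleophilic; benzoate 2 has no α-hydrogen to quench it, and the extra base covers the acidic C–H of the product.

Step 5
Reactants: 8 6-{6-[3,4-bis(allyloxy)phenyl]-5-(benzyloxy)-2,4,6-trioxohexyl}-2,2-dimethyl-4H-1,3-dioxin-4-one
Product: 10 methyl 8-(benzyloxy)-9-[3,4-bis(allyloxy)phenyl]-3,5,7,9-tetraoxononanoate (racemic at C8), via acylketene 9 (not isolated)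
Conditions: MeOH (10 equiv), PhMe, 110 °C, sealed tube; evaporate and use crude
Reagents that add atoms: methanol, CO
Why: Thermal retro-hetero-Diels–Alder fragmentation of the dioxinone expels acetone and leaves an acylketene that methanol traps as the β-keto ester; the medium is neutral, so the largely enolised polycarbonyl chain is delivered unfolded.

Step 6
Reactants: 10 methyl 8-(benzyloxy)-9-[3,4-bis(allyloxy)phenyl]-3,5,7,9-tetraoxononanoate
Product: 12 3-(benzyloxy)-5,7-dihydroxy-2-[3,4-bis(allyloxy)phenyl]-4H-chromen-4-one, via acylphloroglucinol diketone 11 (not isolated)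
Conditions: Mg(OMe)2 (6 equiv), MeOH, rt to 65 °C; then aq. HCl to pH 1, 50 °C
Reagents that add atoms: none
Why: Proposed new method: excess Mg(OMe)2 turns 10 into a magnesium polyenolate in which the C7/C9 diketone is held as a six-membered chelate by deprotonation at C8, so neither C7 nor C9 can act as an aldol acceptor, while the ester carbon C1, next to the least acidic methylene C2, stays electrophilic; the carbanion at C6 attacks C1 (6-exo-trig Claisen closure of ring A), methoxide leaves, and the cyclohexanetrione tautomerises irreversibly to the acylphloroglucinol 11. On acidification the side-chain diketone of 11 is released from magnesium, a hydroxyl ortho to the acyl group adds to the aroyl carbon C9 (6-exo-trig hemiketal formation), and acid-catalysed loss of water toward C8 gives the pyranone ring C of 12. The closest known reaction types are the base-mediated Claisen cyclisation of methyl 3,5,7-trioxoalkanoates to acylphloroglucinols and the acid cyclodehydration of 1-(2-hydroxyaryl)-1,3-diketones that ends a Baker–Venkataraman flavone synthesis; new here is that one pentacarbonyl chain carrying the C3 oxygen and ring B passes through both in one flask. No stereocentre is formed, and the racemic centre C8 of 10 becomes the sp2 carbon C3. The selectivity needed is Claisen (C6 to C1) over aldol (C2 to C7 or C4 to C9) folding, secured by the chelated, enolised state of C7 and C9 and by the aromatisation that follows only the Claisen mode; addition of C8 to C3 is reversible because its product cannot aromatise. Ring C can close in one way only, since both hydroxyls flanking the acyl group of 11 are equivalent and C9 is the only carbonyl within reach. Allyl and benzyl ethers should survive both the basic and the acidic stage.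

Step 7
Reactants: 12 3-(benzyloxy)-5,7-dihydroxy-2-[3,4-bis(allyloxy)phenyl]-4H-chromen-4-one
Product: 13 3,5,7-tris(benzyloxy)-2-[3,4-bis(allyloxy)phenyl]-4H-chromen-4-one
Conditions: BnBr (3 equiv), K2CO3, DMF, 70 °C
Reagents that add atoms: benzyl bromide, BrCc1ccccc1
Why: Williamson benzylation; the 7-hydroxyl reacts readily and the chelated 5-hydroxyl follows with excess halide and heat in DMF, as in the perbenzylation of 5-hydroxyflavonols.

Step 8
Reactants: 13 3,5,7-tris(benzyloxy)-2-[3,4-bis(allyloxy)phenyl]-4H-chromen-4-one
Product: 14 3,5,7-tris(benzyloxy)-2-(3,4-dihydroxyphenyl)-4H-chromen-4-one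
Conditions: Pd(PPh3)4 (5 mol %), morpholine (10 equiv), THF, rt, argon
Reagents that add atoms: none
Why: Tsuji–Trost deallylation: zerovalent palladium ionises the aryl allyl ethers to π-allylpalladium complexes that morpholine captures; benzyl ethers and the chromenone are inert.

Step 9
Reactants: 14 3,5,7-tris(benzyloxy)-2-(3,4-dihydroxyphenyl)-4H-chromen-4-one
Product: 15 4-[3,5,7-tris(benzyloxy)-4-oxo-4H-chromen-2-yl]-1,2-phenylene bis(hydrogen sulfate) (handled as the disodium salt)
Conditions: SO3·pyridine (10 equiv), pyridine, 40 °C; then aq. NaHCO3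
Reagents that add atoms: sulfur trioxide–pyridine complex, [O-]S(=O)(=O)[n+]1ccccc1
Why: O-Sulfation of the only two free hydroxyls by the SO3–amine complex; the excess drives the slower second sulfation beside the first sulfate anion, and the bicarbonate work-up replaces pyridinium, which would poison the hydrogenolysis catalyst, by sodium.

Step 10
Reactants: 15 4-[3,5,7-tris(benzyloxy)-4-oxo-4H-chromen-2-yl]-1,2-phenylene bis(hydrogen sulfate)
Product: 16 4-(3,5,7-trihydroxy-4-oxo-4H-chromen-2-yl)-1,2-phenylene bis(hydrogen sulfate) (quercetin 3',4'-disulfate)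
Conditions: H2 (1 atm), Pd/C, THF–MeOH–H2O, rt; then acid-form sulfonic acid resin, 0 °C
Reagents that add atoms: none
Why: Hydrogenolysis of the three benzyl ethers over Pd/C under neutral conditions, which aryl sulfate salts tolerate; a brief cold pass through acid resin gives the neutral form drawn for the target.

## Compound list

1 | methyl 3,4-dihydroxybenzoate | COC(=O)c1ccc(O)c(O)c1 | starting material
2 | methyl 3,4-bis(allyloxy)benzoate | COC(=O)c1ccc(OCC=C)c(OCC=C)c1 | intermediate
3 | 2,2,6-trimethyl-4H-1,3-dioxin-4-one | CC1=CC(=O)OC(C)(C)O1 | starting material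
4 | acetyl chloride | CC(Cl)=O | starting material
5 | 2,2-dimethyl-6-(2-oxopropyl)-4H-1,3-dioxin-4-one | CC(=O)CC1=CC(=O)OC(C)(C)O1 | intermediate
6 | benzyloxyacetyl chloride | O=C(Cl)COCc1ccccc1 | starting material
7 | 6-[5-(benzyloxy)-2,4-dioxopentyl]-2,2-dimethyl-4H-1,3-dioxin-4-one | CC1(C)OC(=O)C=C(CC(=O)CC(=O)COCc2ccccc2)O1 | intermediate
8 | 6-{6-[3,4-bis(allyloxy)phenyl]-5-(benzyloxy)-2,4,6-trioxohexyl}-2,2-dimethyl-4H-1,3-dioxin-4-one (racemic) | CC1(C)OC(=O)C=C(CC(=O)CC(=O)C(OCc2ccccc2)C(=O)c2ccc(OCC=C)c(OCC=C)c2)O1 | intermediate
9 | 8-(benzyloxy)-9-[3,4-bis(allyloxy)phenyl]-3,5,7,9-tetraoxonon-1-en-1-one (acylketene, racemic) | O=C=CC(=O)CC(=O)CC(=O)C(OCc1ccccc1)C(=O)c1ccc(OCC=C)c(OCC=C)c1 | intermediate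
10 | methyl 8-(benzyloxy)-9-[3,4-bis(allyloxy)phenyl]-3,5,7,9-tetraoxononanoate (racemic) | COC(=O)CC(=O)CC(=O)CC(=O)C(OCc1ccccc1)C(=O)c1ccc(OCC=C)c(OCC=C)c1 | intermediate
11 | 2-(benzyloxy)-1-[3,4-bis(allyloxy)phenyl]-3-(2,4,6-trihydroxyphenyl)propane-1,3-dione (racemic) | O=C(c1c(O)cc(O)cc1O)C(OCc1ccccc1)C(=O)c1ccc(OCC=C)c(OCC=C)c1 | intermediate
12 | 3-(benzyloxy)-5,7-dihydroxy-2-[3,4-bis(allyloxy)phenyl]-4H-chromen-4-one | O=c1c(OCc2ccccc2)c(-c2ccc(OCC=C)c(OCC=C)c2)oc2cc(O)cc(O)c12 | intermediate
13 | 3,5,7-tris(benzyloxy)-2-[3,4-bis(allyloxy)phenyl]-4H-chromen-4-one | O=c1c(OCc2ccccc2)c(-c2ccc(OCC=C)c(OCC=C)c2)oc2cc(OCc3ccccc3)cc(OCc3ccccc3)c12 | intermediate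
14 | 3,5,7-tris(benzyloxy)-2-(3,4-dihydroxyphenyl)-4H-chromen-4-one | O=c1c(OCc2ccccc2)c(-c2ccc(O)c(O)c2)oc2cc(OCc3ccccc3)cc(OCc3ccccc3)c12 | intermediate
15 | 4-[3,5,7-tris(benzyloxy)-4-oxo-4H-chromen-2-yl]-1,2-phenylene bis(hydrogen sulfate) | O=c1c(OCc2ccccc2)c(-c2ccc(OS(=O)(=O)O)c(OS(=O)(=O)O)c2)oc2cc(OCc3ccccc3)cc(OCc3ccccc3)c12 | intermediate
16 | 4-(3,5,7-trihydroxy-4-oxo-4H-chromen-2-yl)-1,2-phenylene bis(hydrogen sulfate) | O=c1c(O)c(-c2ccc(OS(=O)(=O)O)c(OS(=O)(=O)O)c2)oc2cc(O)cc(O)c12 | target

## Step count and risks

Total: 10 steps. Longest linear sequence: 9 steps (3 to 16, steps 2 to 10); step 1 is a one-step branch.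

**Step 6 (key step).** The chain may fold the wrong way. Aldol closure of C2 onto C7 or of C4 onto C9 can occur in the fraction of polyenolate where the C7/C9 chelate is not maintained. The C5 enolate may lactonise onto the ester. Methoxide may cleave the α-benzyloxy diketone by a retro-Claisen reaction, since that diketone is less enolised than an unsubstituted one. The fallback uses known chemistry and separates the two ring closures. It sets out from 7: thermolysis in toluene–methanol gives methyl 8-(benzyloxy)-3,5,7-trioxooctanoate F1, whose Mg(OMe)2-mediated Claisen cyclisation, the established triketo ester to acylphloroglucinol reaction, gives 2-(benzyloxy)-1-(2,4,6-trihydroxyphenyl)ethan-1-one F2. Benzyl bromide and K2CO3 etherify the two non-chelated hydroxyls to 2-(benzyloxy)-1-[2,4-bis(benzyloxy)-6-hydroxyphenyl]ethan-1-one F3. Crossed Claisen condensation of the dilithium salt of F3 (LiN(SiMe3)2, THF) with ester 2 gives 1-[2,4-bis(benzyloxy)-6-hydroxyphenyl]-2-(benzyloxy)-3-[3,4-bis(allyloxy)phenyl]propane-1,3-dione F4, and mild acid cyclodehydration returns to the route at 13, so step 7 is not needed.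

**Step 4.** Formation of the trianion at the alkoxy-bearing terminus may be incomplete, or proton transfer from the diketone product to unreacted trianion may outrun addition to the electron-rich, sluggish benzoate, so that conversion stalls. The fallback avoids the trianion and sets out from 5. Allylation of commercial 3,4-dihydroxybenzaldehyde gives 3,4-bis(allyloxy)benzaldehyde F5. Aldol addition of the lithium enolate of commercial 2-(benzyloxy)-N-methoxy-N-methylacetamide to it gives 3-[3,4-bis(allyloxy)phenyl]-2-(benzyloxy)-3-hydroxy-N-methoxy-N-methylpropanamide F6, a diastereomer mixture whose two centres later become sp2. Silylation (TBSCl, imidazole) gives 3-[3,4-bis(allyloxy)phenyl]-2-(benzyloxy)-3-[(tert-butyldimethylsilyl)oxy]-N-methoxy-N-methylpropanamide F7. Acylation of the dianion of 5 by this Weinreb amide gives 6-{6-[3,4-bis(allyloxy)phenyl]-5-(benzyloxy)-6-[(tert-butyldimethylsilyl)oxy]-2,4-dioxohexyl}-2,2-dimethyl-4H-1,3-dioxin-4-one F8. HF·pyridine frees 6-{6-[3,4-bis(allyloxy)phenyl]-5-(benzyloxy)-6-hydroxy-2,4-dioxohexyl}-2,2-dimethyl-4H-1,3-dioxin-4-one F9, and oxidation of the benzylic alcohol with MnO2 returns to the route at 8.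

**Step 5.** At 110 °C the freed chain may cyclise early (aldol aromatisation or lactonisation to a 4-hydroxy-2-pyranone), or an internal enol may capture the acylketene before methanol does. The fallback drops the thermolysis and the isolation of 10: it sets out from 8, whose dioxinone is opened by methoxide (K2CO3 in MeOH, then Mg(OMe)2) with loss of acetone, so that 10 forms as its enolate and folds at once under the conditions of step 6. It returns to the route at 12 and makes no new compound.

**Step 7.** Etherification of the chelated 5-hydroxyl may stay incomplete, or forcing conditions may cause C-benzylation of ring A. The fallback leaves the 5-hydroxyl free and relies on its low nucleophilicity. It sets out from 12: one equivalent of benzyl bromide with K2CO3 at rt gives 3,7-bis(benzyloxy)-5-hydroxy-2-[3,4-bis(allyloxy)phenyl]-4H-chromen-4-one F10. Deallylation as in step 8 gives 3,7-bis(benzyloxy)-2-(3,4-dihydroxyphenyl)-5-hydroxy-4H-chromen-4-one F11. Sulfation at rt with a limited excess of SO3·pyridine gives 4-[3,7-bis(benzyloxy)-5-hydroxy-4-oxo-4H-chromen-2-yl]-1,2-phenylene bis(hydrogen sulfate) F12, and hydrogenolysis as in step 10 returns to the route at 16.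

**Step 9.** Sulfation may stall at the monosulfate, because the second hydroxyl sits beside an anionic sulfate, and sulfate may be lost on work-up if the medium turns acidic. The fallback installs the sulfates as protected diesters. It sets out from 14: 2,2,2-trichloroethyl chlorosulfate with Et3N and DMAP gives the neutral, chromatographable 4-[3,5,7-tris(benzyloxy)-4-oxo-4H-chromen-2-yl]-1,2-phenylene bis(2,2,2-trichloroethyl) bis(sulfate) F13. Zn and HCO2NH4 in methanol remove the trichloroethyl groups by reductive fragmentation and return to the route at 15.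

## Further compounds

F1 | step 6 | methyl 8-(benzyloxy)-3,5,7-trioxooctanoate | COC(=O)CC(=O)CC(=O)CC(=O)COCc1ccccc1
F2 | step 6 | 2-(benzyloxy)-1-(2,4,6-trihydroxyphenyl)ethan-1-one | O=C(COCc1ccccc1)c1c(O)cc(O)cc1O
F3 | step 6 | 2-(benzyloxy)-1-[2,4-bis(benzyloxy)-6-hydroxyphenyl]ethan-1-one | O=C(COCc1ccccc1)c1c(O)cc(OCc2ccccc2)cc1OCc1ccccc1
F4 | step 6 | 1-[2,4-bis(benzyloxy)-6-hydroxyphenyl]-2-(benzyloxy)-3-[3,4-bis(allyloxy)phenyl]propane-1,3-dione (racemic) | O=C(c1c(O)cc(OCc2ccccc2)cc1OCc1ccccc1)C(OCc1ccccc1)C(=O)c1ccc(OCC=C)c(OCC=C)c1
F5 | step 4 | 3,4-bis(allyloxy)benzaldehyde | O=Cc1ccc(OCC=C)c(OCC=C)c1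
F6 | step 4 | 3-[3,4-bis(allyloxy)phenyl]-2-(benzyloxy)-3-hydroxy-N-methoxy-N-methylpropanamide (racemic mixture of diastereomers) | CON(C)C(=O)C(OCc1ccccc1)C(O)c1ccc(OCC=C)c(OCC=C)c1
F7 | step 4 | 3-[3,4-bis(allyloxy)phenyl]-2-(benzyloxy)-3-[(tert-butyldimethylsilyl)oxy]-N-methoxy-N-methylpropanamide (racemic mixture of diastereomers) | CON(C)C(=O)C(OCc1ccccc1)C(O[Si](C)(C)C(C)(C)C)c1ccc(OCC=C)c(OCC=C)c1
F8 | step 4 | 6-{6-[3,4-bis(allyloxy)phenyl]-5-(benzyloxy)-6-[(tert-butyldimethylsilyl)oxy]-2,4-dioxohexyl}-2,2-dimethyl-4H-1,3-dioxin-4-one (racemic mixture of diastereomers) | CC1(C)OC(=O)C=C(CC(=O)CC(=O)C(OCc2ccccc2)C(O[Si](C)(C)C(C)(C)C)c2ccc(OCC=C)c(OCC=C)c2)O1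
F9 | step 4 | 6-{6-[3,4-bis(allyloxy)phenyl]-5-(benzyloxy)-6-hydroxy-2,4-dioxohexyl}-2,2-dimethyl-4H-1,3-dioxin-4-one (racemic mixture of diastereomers) | CC1(C)OC(=O)C=C(CC(=O)CC(=O)C(OCc2ccccc2)C(O)c2ccc(OCC=C)c(OCC=C)c2)O1
F0 | step 5 | none | none
F10 | step 7 | 3,7-bis(benzyloxy)-5-hydroxy-2-[3,4-bis(allyloxy)phenyl]-4H-chromen-4-one | O=c1c(OCc2ccccc2)c(-c2ccc(OCC=C)c(OCC=C)c2)oc2cc(OCc3ccccc3)cc(O)c12
F11 | step 7 | 3,7-bis(benzyloxy)-2-(3,4-dihydroxyphenyl)-5-hydroxy-4H-chromen-4-one | O=c1c(OCc2ccccc2)c(-c2ccc(O)c(O)c2)oc2cc(OCc3ccccc3)cc(O)c12
F12 | step 7 | 4-[3,7-bis(benzyloxy)-5-hydroxy-4-oxo-4H-chromen-2-yl]-1,2-phenylene bis(hydrogen sulfate) | O=c1c(OCc2ccccc2)c(-c2ccc(OS(=O)(=O)O)c(OS(=O)(=O)O)c2)oc2cc(OCc3ccccc3)cc(O)c12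
F13 | step 9 | 4-[3,5,7-tris(benzyloxy)-4-oxo-4H-chromen-2-yl]-1,2-phenylene bis(2,2,2-trichloroethyl) bis(sulfate) | O=c1c(OCc2ccccc2)c(-c2ccc(OS(=O)(=O)OCC(Cl)(Cl)Cl)c(OS(=O)(=O)OCC(Cl)(Cl)Cl)c2)oc2cc(OCc3ccccc3)cc(OCc3ccccc3)c12
A1 | alternative 1 | 3,5-bis(benzyloxy)-2-iodophenol | Oc1cc(OCc2ccccc2)cc(OCc2ccccc2)c1I
A2 | alternative 1 | 4-ethynyl-1,2-bis(methoxymethoxy)benzene | C#Cc1ccc(OCOC)c(OCOC)c1
A3 | alternative 1 | carbon monoxide | [C-]#[O+]
A4 | alternative 1 | 5,7-bis(benzyloxy)-2-[3,4-bis(methoxymethoxy)phenyl]-4H-chromen-4-one | O=c1cc(-c2ccc(OCOC)c(OCOC)c2)oc2cc(OCc3ccccc3)cc(OCc3ccccc3)c12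
A5 | alternative 2 | 3-(benzyloxy)-6-(2-diazoacetyl)-2-[3,4-bis(methoxymethoxy)phenyl]-4H-pyran-4-one | [N-]=[N+]=CC(=O)c1cc(=O)c(OCc2ccccc2)c(-c2ccc(OCOC)c(OCOC)c2)o1
A6 | alternative 2 | (triisopropylsilyloxy)acetylene | C#CO[Si](C(C)C)(C(C)C)C(C)C
A7 | alternative 2 | 3-(benzyloxy)-5-hydroxy-7-(triisopropylsilyloxy)-2-[3,4-bis(methoxymethoxy)phenyl]-4H-chromen-4-one | O=c1c(OCc2ccccc2)c(-c2ccc(OCOC)c(OCOC)c2)oc2cc(O[Si](C(C)C)(C(C)C)C(C)C)cc(O)c12
A8 | alternative 3 | (E)-2-(benzyloxy)-3-[3,5-bis(benzyloxy)phenoxy]-3-[3,4-bis(pivaloyloxy)phenyl]acrylic acid | O=C(O)/C(OCc1ccccc1)=C(\Oc1cc(OCc2ccccc2)cc(OCc2ccccc2)c1)c1ccc(OC(=O)C(C)(C)C)c(OC(=O)C(C)(C)C)c1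
A9 | alternative 3 | 3,5,7-tris(benzyloxy)-2-[3,4-bis(pivaloyloxy)phenyl]-4H-chromen-4-one | O=c1c(OCc2ccccc2)c(-c2ccc(OC(=O)C(C)(C)C)c(OC(=O)C(C)(C)C)c2)oc2cc(OCc3ccccc3)cc(OCc3ccccc3)c12
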